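**Direct plan and its weak points**

A direct plan would build the benzofuran first and ring C last by a polyketide-type condensation: acetylacetone A1 would be prenylated at both terminal carbons through its dianions to diketone A2, and the dianion of A2 would be acylated by the 6-allyloxybenzofuran-2-carboxylic ester A3 to triketone A4.
Aqueous base would close A4 by aldol condensation and aromatization to the symmetric resorcinol A5; one equivalent of a methylating agent would give monoether A6, and palladium-catalysed deallylation would give the target.
(a) The mono-O-methylation of A5 would be weak: the two hydroxyls are equivalent, so the step is statistical, and diol, monoether and diether would have to be separated and recycled at the most advanced stage.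
(b) The acylation/aldol pair that makes ring C would be weak: an excess of the dianion of A2 is spent per ester, and the closure is an aldol of a branched enolate onto a hindered aryl ketone in warm base, where retro-Claisen cleavage of the tricarbonyl chain competes.
(c) The double terminal prenylation of A1 (mono-, di- and internally alkylated products from successive dianions) and the allyl ether that is put on and taken off again would add operations that build no skeleton.

**Retrosynthetic overview of the new route**

Labels: ring C = benzene C1'–C6' (C1' on benzofuran C2, prenyl on C2' and C6', OH on C3', H on C4', OMe on C5'); ring A = benzo ring; ring B = furan.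
1. Ring B closes last: O1–C2 and C3–C3a are cut, giving terminal alkyne 20 (all of ring C) and 4-iodoresorcinol 21 (ring A), joined by a domino Sonogashira coupling/5-endo-dig annulation.
2. Ring C is made by benzannulation (key): cyclobutenone 10 (C1', C2', C3', C6', both prenyls and the alkyne in place) takes up methoxyacetylene 14 (C4', C5', OMe), forming C3'–C4' and C5'–C6', and the dienylketene closes C2'–C3' by six-electron electrocyclization.
3. Cyclobutenone 10 comes in three steps from ethoxyacetylene, prenyl bromide and (trimethylsilyl)acetylene: thermal ynol ether/ketene dimerization gives the diprenyl four-membered ring, and acetylide addition/hydrolysis attaches the alkyne to C1'.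
4. By design the C3' hydroxyl is the former ketone oxygen and the C5' methoxyl comes from 14, so there is no statistical methylation, no oxygen protecting group and no dianion chemistry, and C1' arrives already flanked by both prenyls.

Key step: step 5

Assumption: methoxyacetylene is not relied on as a stock chemical; it would be made (step 4) and used as a cold toluene solution. The target is achiral, so no stereocentre has to be set.

**Route**

Step 1
Reactants: 1 ethoxyacetylene; 2 prenyl bromide
Product: 4 1-ethoxy-5-methylhex-4-en-1-yne, via lithium ethoxyacetylide 3 (not isolated)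
Conditions: n-BuLi (1.05 equiv), THF, −78 °C; 2 (1.0 equiv), DMPU, −78 °C to rt; distil
Reagents that add atoms: prenyl bromide (compound 2), CC(C)=CCBr
Why: Alkylation of a lithium alkoxyacetylide: the acetylide carbon displaces bromide at the primary carbon of prenyl bromide (SN2, not SN2' at the hindered tertiary end), and the weakly basic acetylide should leave the doubly activated CH2 of the skipped enyne alone.

Step 2
Reactants: 4 1-ethoxy-5-methylhex-4-en-1-yne (two molecules)
Product: 6 3-ethoxy-2,4-bis(3-methylbut-2-en-1-yl)cyclobut-2-en-1-one, via prenylketene 5 (not isolated)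
Conditions: toluene (1 M), 110 °C, Ar
Reagents that add atoms: none
Why: Thermal retro-ene fragmentation of the ethyl ynol ether (loss of ethene) gives prenylketene 5, which a second molecule of 4 captures in a regiospecific [2+2] cycloaddition (ketene carbonyl carbon to the nucleophilic β-carbon of the ynol ether), the established entry to 2,4-dialkyl-3-ethoxycyclobutenones; the new C4 centre is racemic and is erased in step 5.

Step 3
Reactants: 6 3-ethoxy-2,4-bis(3-methylbut-2-en-1-yl)cyclobut-2-en-1-one; 7 (trimethylsilyl)acetylene
Product: 10 2,4-bis(3-methylbut-2-en-1-yl)-3-[(trimethylsilyl)ethynyl]cyclobut-2-en-1-one, via lithium (trimethylsilyl)acetylide 8 (not isolated), via carbinol adduct 9 (not isolated)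
Conditions: 7 (1.3 equiv), n-BuLi (1.25 equiv), THF, −78 °C; 6, −78 to −20 °C; 1 M HCl, 0 °C
Reagents that add atoms: (trimethylsilyl)acetylene (compound 7), C#C[Si](C)(C)C; water, O
Why: 1,2-Addition of an alkynyllithium to a vinylogous ester, then acid hydrolysis with allylic transposition (Stork–Danheiser-type carbonyl transposition on a 3-ethoxycyclobutenone): enolization at C4 would give an antiaromatic cyclobutadienolate and so should not compete, and cold dilute acid unmasks the ketone at the former enol ether carbon without touching the prenyl groups or the C–Si bond; the carbinol centre is transient and C4 stays racemic.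

Step 4
Reactants: 11 chloroacetaldehyde dimethyl acetal
Product: 14 methoxyacetylene, via 1-chloro-2-methoxyethene 12 (not isolated), via sodium methoxyacetylide 13 (not isolated)
Conditions: NaNH2 (3 equiv), liq. NH3, −33 °C; evaporate NH3; cold satd aq NaCl, −20 °C; distil (bp about 23 °C) into cold toluene
Reagents that add atoms: none
Why: Double base-induced elimination (methanol, then hydrogen chloride) from a chloroacetal with sodium amide, the classical preparation of alkoxyacetylenes; the acetylide salt protects the product until the aqueous quench.

Step 5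
Reactants: 10 2,4-bis(3-methylbut-2-en-1-yl)-3-[(trimethylsilyl)ethynyl]cyclobut-2-en-1-one; 14 methoxyacetylene
Product: 20 3-ethynyl-5-methoxy-2,4-bis(3-methylbut-2-en-1-yl)phenol, via vinylketene 15 (not isolated), via vinylcyclobutenone 16 (not isolated), via dienylketene 17 (not isolated), via cyclohexadienone 18 (not isolated), via silylalkynyl phenol 19 (not isolated)
Conditions: 14 (3 equiv), toluene, sealed tube, 80 °C then 110 °C; evaporate; K2CO3 (2 equiv), MeOH, rt
Reagents that add atoms: methoxyacetylene (compound 14), COC#C
Why: Danheiser benzannulation, a pericyclic cascade with close precedent for cyclobutenones and alkoxyacetylenes giving resorcinol monoethers: heat opens 10 by a four-electron conrotatory electrocyclic reaction (C4 prenyl turning outward) to vinylketene 15, whose C=C=O unit adds 14 in a [2+2] cycloaddition to vinylcyclobutenone 16, a second four-electron opening gives dienylketene 17, and a thermal six-electron disrotatory electrocyclization followed by tautomerization of dienone 18 gives phenol 19. Ring C is thus closed by the electrocyclization at C2'–C3' (ketene carbon onto the prenyl-bearing CH terminus), after the two alkyne carbons C4' and C5' have been inserted between C3' and C6' through the new bonds C3'–C4' and C5'–C6'. No stereocentre remains, since the racemic centres of 10, 16 and 18 all become aromatic carbons. The only selectivity needed is regiochemical: the nucleophilic CH of 14 bonds to the ketene carbonyl carbon, so OMe ends meta to OH with the lone C–H between them, and the identical prenyl groups on C2 and C4 of 10 place the alkynyl carbon C1' between them. The hydroxyl at C3' is the former ketone oxygen and the methoxyl at C5' comes from 14, so the two oxygens are never equivalent. The carbonate/methanol treatment should cleave any aryl ester formed when the phenol traps a ketene and removes the C-silyl group to give 20.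

Step 6
Reactants: 20 3-ethynyl-5-methoxy-2,4-bis(3-methylbut-2-en-1-yl)phenol; 21 4-iodoresorcinol
Product: 23 2-[3-hydroxy-5-methoxy-2,6-bis(3-methylbut-2-en-1-yl)phenyl]-1-benzofuran-6-ol, via diarylalkyne 22 (not isolated)
Conditions: 21 (1.2 equiv), Pd(PPh3)2Cl2 (5 mol %), CuI (10 mol %), Et3N (5 equiv), DMF, degassed, 65 °C, Ar
Reagents that add atoms: 4-iodoresorcinol (compound 21), Oc1ccc(I)c(O)c1
Why: Sonogashira coupling followed in the same flask by 5-endo-dig hydroalkoxylation (the domino coupling/heteroannulation of ortho-iodophenols with terminal alkynes): zerovalent palladium formed from the divalent precatalyst inserts into the C–I bond, the copper acetylide of 20 transmetalates, reductive elimination gives diarylalkyne 22, and only the ring A hydroxyl ortho to the alkyne can reach the metal-activated triple bond, so O1–C2 closes the furan while the C3' hydroxyl (meta to the alkyne) and the 6-hydroxyl stay free.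

**Compound list**

1 | ethoxyacetylene (ethoxyethyne) | C#COCC | starting material
2 | prenyl bromide (1-bromo-3-methylbut-2-ene) | CC(C)=CCBr | starting material
3 | lithium ethoxyacetylide (formed in the flask, not isolated) | [Li]C#COCC | intermediate
4 | 1-ethoxy-5-methylhex-4-en-1-yne | CCOC#CCC=C(C)C | intermediate
5 | prenylketene, 5-methylhexa-1,4-dien-1-one (formed in the flask, not isolated) | O=C=CCC=C(C)C | intermediate
6 | 3-ethoxy-2,4-bis(3-methylbut-2-en-1-yl)cyclobut-2-en-1-one (racemic at C4) | CCOC1=C(CC=C(C)C)C(=O)C1CC=C(C)C | intermediate
7 | (trimethylsilyl)acetylene (ethynyltrimethylsilane) | C#C[Si](C)(C)C | starting material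
8 | lithium (trimethylsilyl)acetylide (formed in the flask, not isolated) | [Li]C#C[Si](C)(C)C | intermediate
9 | carbinol adduct, 3-ethoxy-2,4-bis(3-methylbut-2-en-1-yl)-1-[(trimethylsilyl)ethynyl]cyclobut-2-en-1-ol (not isolated, diastereomer mixture) | CCOC1=C(CC=C(C)C)C(O)(C#C[Si](C)(C)C)C1CC=C(C)C | intermediate
10 | 2,4-bis(3-methylbut-2-en-1-yl)-3-[(trimethylsilyl)ethynyl]cyclobut-2-en-1-one (racemic at C4) | CC(C)=CCC1C(=O)C(CC=C(C)C)=C1C#C[Si](C)(C)C | intermediate
11 | chloroacetaldehyde dimethyl acetal (2-chloro-1,1-dimethoxyethane) | COC(CCl)OC | starting material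
12 | 1-chloro-2-methoxyethene (not isolated, E/Z mixture) | COC=CCl | intermediate
13 | sodium methoxyacetylide (not isolated) | [Na]C#COC | intermediate
14 | methoxyacetylene (methoxyethyne) | COC#C | intermediate
15 | vinylketene, 7-methyl-2-(3-methylbut-2-en-1-yl)-3-[(trimethylsilyl)ethynyl]octa-1,3,6-trien-1-one (not isolated; C4 chain trans to the ketene carbon) | O=C=C(CC=C(C)C)/C(C#C[Si](C)(C)C)=C/CC=C(C)C | intermediate
16 | vinylcyclobutenone, 3-methoxy-4-(3-methylbut-2-en-1-yl)-4-{5-methyl-1-[(trimethylsilyl)ethynyl]hexa-1,4-dien-1-yl}cyclobut-2-en-1-one (not isolated, racemic) | COC1=CC(=O)C1(CC=C(C)C)/C(C#C[Si](C)(C)C)=C/CC=C(C)C | intermediate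
17 | dienylketene, 3-methoxy-9-methyl-4-(3-methylbut-2-en-1-yl)-5-[(trimethylsilyl)ethynyl]deca-1,3,5,8-tetraen-1-one (not isolated) | O=C=C/C(OC)=C(CC=C(C)C)\C(C#C[Si](C)(C)C)=C\CC=C(C)C | intermediate
18 | cyclohexadienone, 3-methoxy-4,6-bis(3-methylbut-2-en-1-yl)-5-[(trimethylsilyl)ethynyl]cyclohexa-2,4-dien-1-one (not isolated, racemic) | O=C1C=C(OC)C(CC=C(C)C)=C(C#C[Si](C)(C)C)C1CC=C(C)C | intermediate
19 | 5-methoxy-2,4-bis(3-methylbut-2-en-1-yl)-3-[(trimethylsilyl)ethynyl]phenol (not isolated) | COc1cc(O)c(CC=C(C)C)c(C#C[Si](C)(C)C)c1CC=C(C)C | intermediate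
20 | 3-ethynyl-5-methoxy-2,4-bis(3-methylbut-2-en-1-yl)phenol | COc1cc(O)c(CC=C(C)C)c(C#C)c1CC=C(C)C | intermediate
21 | 4-iodoresorcinol (4-iodobenzene-1,3-diol) | Oc1ccc(I)c(O)c1 | starting material
22 | diarylalkyne, 4-{[3-hydroxy-5-methoxy-2,6-bis(3-methylbut-2-en-1-yl)phenyl]ethynyl}benzene-1,3-diol (not isolated) | COc1cc(O)c(CC=C(C)C)c(C#Cc2ccc(O)cc2O)c1CC=C(C)C | intermediate
23 | 2-[3-hydroxy-5-methoxy-2,6-bis(3-methylbut-2-en-1-yl)phenyl]-1-benzofuran-6-ol (achiral) | COc1cc(O)c(CC=C(C)C)c(-c2cc3ccc(O)cc3o2)c1CC=C(C)C | target

**Step count and risks**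

Total step count: 6. Longest linear sequence: 5 (steps 1, 2, 3, 5, 6); step 4 is a one-step branch.

Steps most likely to fail:

1. Step 5 (key step). The vinylketene from 10 may be consumed by self-condensation or by the product phenol faster than the small, volatile ynol ether adds, or 14 may be lost from solution before the ring opening sets in. The fallback sets out from 10 and comes back at 16. The alkyne is replaced by an alkene of the ketene acetal class in a stepwise polar annulation. Heating 10 with 1,1-dimethoxyethene F1 (purchased, 5 equiv) in toluene at 80–100 °C should trap vinylketene 15, through a zwitterion, as 3,3-dimethoxy-2-(3-methylbut-2-en-1-yl)-2-{5-methyl-1-[(trimethylsilyl)ethynyl]hexa-1,4-dien-1-yl}cyclobutan-1-one F2. Loss of methanol from F2 on further heating or on silica gives 16, which continues to 19 and 20 as in step 5. Either mode of closure of the zwitterion should lead, after loss of methanol, to the same phenol 19, because C2 and C4 of 10 carry the same substituent.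

2. Step 6. Oxidative addition into the electron-rich, unprotected iodoresorcinol may be slow, so that the hindered terminal alkyne dimerises oxidatively (Glaser) or the annulation stalls at the diarylalkyne stage. The fallback sets out from 6 and comes back at 23. The C1'–C2 bond is made by organolithium addition before ring C exists, and an intact benzofuran is carried through the benzannulation, so no cross-coupling at the hindered position is needed. 1-Benzofuran-6-ol F3 (purchased) is silylated (TBSCl, imidazole, DMF) to tert-butyl(1-benzofuran-6-yloxy)dimethylsilane F4. F4 is lithiated at C2 (n-BuLi, THF, −78 °C) and added to 6; acid work-up as in step 3 should give 3-[6-(tert-butyldimethylsilyloxy)-1-benzofuran-2-yl]-2,4-bis(3-methylbut-2-en-1-yl)cyclobut-2-en-1-one F5. Benzannulation of F5 with 14 under the conditions of step 5 (without the carbonate treatment) should give 3-[6-(tert-butyldimethylsilyloxy)-1-benzofuran-2-yl]-5-methoxy-2,4-bis(3-methylbut-2-en-1-yl)phenol F6, and TBAF (THF, 0 °C) then gives 23.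

3. Step 2. The retro-ene fragmentation needs about 110 °C, where the ketene may dimerise and the skipped enyne may isomerise, and half of 4 is spent as the ketene source by design. The fallback sets out from 4 and comes back at 6. The ketene is generated at room temperature by dehydrohalogenation instead. 5-Methylhex-4-enoic acid F7 (purchased) is converted with (COCl)2 and catalytic DMF in CH2Cl2 to 5-methylhex-4-enoyl chloride F8. F8 is added slowly to 4 (1 equiv) and Et3N in Et2O at rt, so that ketene 5 forms in the presence of the ynol ether and adds to it to give 6.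

**Further compounds**

F1 | step 5 | 1,1-dimethoxyethene (ketene dimethyl acetal, purchased) | C=C(OC)OC
F2 | step 5 | 3,3-dimethoxy-2-(3-methylbut-2-en-1-yl)-2-{5-methyl-1-[(trimethylsilyl)ethynyl]hexa-1,4-dien-1-yl}cyclobutan-1-one (racemic) | COC1(OC)CC(=O)C1(CC=C(C)C)/C(C#C[Si](C)(C)C)=C/CC=C(C)C
F3 | step 6 | 1-benzofuran-6-ol (purchased) | Oc1ccc2ccoc2c1
F4 | step 6 | tert-butyl(1-benzofuran-6-yloxy)dimethylsilane | CC(C)(C)[Si](C)(C)Oc1ccc2ccoc2c1
F5 | step 6 | 3-[6-(tert-butyldimethylsilyloxy)-1-benzofuran-2-yl]-2,4-bis(3-methylbut-2-en-1-yl)cyclobut-2-en-1-one (racemic) | CC(C)=CCC1C(=O)C(CC=C(C)C)=C1c1cc2ccc(O[Si](C)(C)C(C)(C)C)cc2o1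
F6 | step 6 | 3-[6-(tert-butyldimethylsilyloxy)-1-benzofuran-2-yl]-5-methoxy-2,4-bis(3-methylbut-2-en-1-yl)phenol | COc1cc(O)c(CC=C(C)C)c(-c2cc3ccc(O[Si](C)(C)C(C)(C)C)cc3o2)c1CC=C(C)C
F7 | step 2 | 5-methylhex-4-enoic acid (purchased) | CC(C)=CCCC(=O)O
F8 | step 2 | 5-methylhex-4-enoyl chloride | CC(C)=CCCC(=O)Cl
A1 | direct plan | acetylacetone (pentane-2,4-dione) | CC(=O)CC(C)=O
A2 | direct plan | 2,12-dimethyltrideca-2,11-diene-6,8-dione | CC(C)=CCCC(=O)CC(=O)CCC=C(C)C
A3 | direct plan | ethyl 6-(allyloxy)-1-benzofuran-2-carboxylate | CCOC(=O)c1cc2ccc(OCC=C)cc2o1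
A4 | direct plan | 1-[6-(allyloxy)-1-benzofuran-2-yl]-9-methyl-2-(3-methylbut-2-en-1-yl)dec-8-ene-1,3,5-trione (racemic) | C=CCOc1ccc2cc(C(=O)C(CC=C(C)C)C(=O)CC(=O)CCC=C(C)C)oc2c1
A5 | direct plan | 5-[6-(allyloxy)-1-benzofuran-2-yl]-4,6-bis(3-methylbut-2-en-1-yl)benzene-1,3-diol | C=CCOc1ccc2cc(-c3c(CC=C(C)C)c(O)cc(O)c3CC=C(C)C)oc2c1
A6 | direct plan | 3-[6-(allyloxy)-1-benzofuran-2-yl]-5-methoxy-2,4-bis(3-methylbut-2-en-1-yl)phenol | C=CCOc1ccc2cc(-c3c(CC=C(C)C)c(O)cc(OC)c3CC=C(C)C)oc2c1
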